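**Plan**

1. Atom and ring names: C1 = ketone carbon, C2 = the stereocenter, (S) by the CIP rules (O-aryl > C1 > C3 > H), C3 = CH2OH carbon; ring A = the 4-hydroxy-3,5-dimethoxyphenyl ring on C1; ring B = the 4-carboxy-2,6-dimethoxyphenoxy ring on C2.
2. Retrosynthesis, in order: the three benzyl groups (ring A phenol, ring B acid, C3–OH) come off; the C1–C2 bond is cut by reversing a CO2 extrusion–recombination, giving a mixed anhydride of the ring A aroyl unit and a racemic ring B 2-aryloxy-3-benzyloxypropanoic acid; then C2–C3 (ester enolate + BnOCH2Cl) and the ring B O–C2 bond (phenol + bromoacetate) are cut.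
3. Enabling feature: C2 is alpha to the ring B ether oxygen, so a carboxyl group placed on it leaves on one-electron oxidation as CO2 and a stabilised alpha-aryloxy radical; C2 is also the neighbour of the aryl ketone carbon C1, which can arrive as an acylnickel. Rings A and B are both syringic acid.
4. Forward: syringic acid gives the ring B phenol ester and the ring A acid chloride; ring B is extended to the C2–C3 acid; the halves are tied as an anhydride (temporary tether, traceless carboxyl) and the C1–C2–C3 chain is joined with loss of CO2, directly at the ketone oxidation level. No ring is formed.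
5. Stereochemistry: C2 is made racemic, erased as a planar radical and reset as (S) by a chiral bis(oxazoline)nickel catalyst in the key step (enantioconvergent). The endgame is base-free because C2–H is enolisable and the beta-hydroxy ketone can dehydrate.

Key step: step 7

Assumption: the sense of induction of the ligand in step 7 cannot be predicted with certainty. The route is written with the enantiomer of Ph-BOX, 2,2'-(propane-2,2-diyl)bis(4-phenyl-4,5-dihydro-1,3-oxazole), that delivers (S)-14; a test run settles the choice.

**Route**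

Step 1
Reactants: 1 syringic acid (4-hydroxy-3,5-dimethoxybenzoic acid); 2 benzyl bromide
Product: 3 benzyl 4-hydroxy-3,5-dimethoxybenzoate
Conditions: BnBr (1.05 equiv), KHCO3 (1.2 equiv), DMF, 40 °C
Reagents that add atoms: benzyl bromide (2), BrCc1ccccc1
Why: Selective SN2 O-alkylation of the carboxylate (benzyl esterification), since KHCO3 deprotonates the acid but not the less acidic 4-OH flanked by two methoxy groups, so ring B keeps its free phenol.

Step 2
Reactants: 3 benzyl 4-hydroxy-3,5-dimethoxybenzoate; 4 tert-butyl bromoacetate
Product: 5 benzyl 4-[2-(tert-butoxy)-2-oxoethoxy]-3,5-dimethoxybenzoate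
Conditions: K2CO3, acetone, reflux
Reagents that add atoms: tert-butyl bromoacetate (4), CC(C)(C)OC(=O)CBr
Why: Williamson ether synthesis in which the phenoxide of 3 displaces bromide from the unhindered alpha-bromo ester; the tert-butyl ester is chosen so that acid can remove it later without touching the benzyl ester.

Step 3
Reactants: 5 benzyl 4-[2-(tert-butoxy)-2-oxoethoxy]-3,5-dimethoxybenzoate; 6 benzyl chloromethyl ether
Product: 7 benzyl 4-{[3-(benzyloxy)-1-(tert-butoxy)-1-oxopropan-2-yl]oxy}-3,5-dimethoxybenzoate (racemic)
Conditions: LiN(iPr)2 (1.1 equiv), THF, −78 °C; then BnOCH2Cl, −78 to −40 °C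
Reagents that add atoms: benzyl chloromethyl ether (6), ClCOCc1ccccc1
Why: Alkylation of a lithium ester enolate with a reactive alpha-chloro ether installs C3 with its oxygen already benzyl-protected; C2 is made racemic on purpose because step 7 erases and resets it, and at −78 °C the hindered amide base and the tert-butyl ester enolate should leave the aryl benzyl ester alone.

Step 4
Reactants: 7 benzyl 4-{[3-(benzyloxy)-1-(tert-butoxy)-1-oxopropan-2-yl]oxy}-3,5-dimethoxybenzoate (racemic)
Product: 8 3-(benzyloxy)-2-{4-[(benzyloxy)carbonyl]-2,6-dimethoxyphenoxy}propanoic acid (racemic)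
Conditions: CF3CO2H/CH2Cl2 (1:3), 0 °C to rt
Reagents that add atoms: none
Why: Acidolysis of the tert-butyl ester (AAL1, loss of the tert-butyl cation as 2-methylpropene) unmasks the carboxylic acid that serves as the traceless radical precursor, while benzyl ester, benzyl ether and aryl methyl ethers are stable to CF3CO2H at room temperature.

Step 5
Reactants: 1 syringic acid; 2 benzyl bromide
Product: 10 4-(benzyloxy)-3,5-dimethoxybenzoic acid, via benzyl 4-(benzyloxy)-3,5-dimethoxybenzoate 9 (not isolated)
Conditions: BnBr (2.3 equiv), K2CO3, DMF, 60 °C; then 2 M NaOH, MeOH, 60 °C; HCl to pH 2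
Reagents that add atoms: benzyl bromide (2), BrCc1ccccc1; sodium hydroxide, [Na+].[OH-]
Why: Exhaustive benzylation (Williamson ether synthesis plus carboxylate alkylation) followed by saponification (BAC2) of the benzyl ester in the same flask leaves only the base-stable aryl benzyl ether, giving the ring A acid from the same starting material as ring B.

Step 6
Reactants: 10 4-(benzyloxy)-3,5-dimethoxybenzoic acid; 11 oxalyl chloride
Product: 12 4-(benzyloxy)-3,5-dimethoxybenzoyl chloride
Conditions: (COCl)2 (1.3 equiv), DMF (cat.), CH2Cl2, 0 °C to rt; evaporate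
Reagents that add atoms: oxalyl chloride (11), ClC(=O)C(=O)Cl
Why: Acid chloride formation through the DMF-derived chloroiminium (Vilsmeier-type) catalyst, to which the benzyl ether and methoxy groups are inert, with the crude chloride used directly after evaporation.

Step 7
Reactants: 8 3-(benzyloxy)-2-{4-[(benzyloxy)carbonyl]-2,6-dimethoxyphenoxy}propanoic acid (racemic); 12 4-(benzyloxy)-3,5-dimethoxybenzoyl chloride
Product: 14 benzyl 4-{[(2S)-3-(benzyloxy)-1-[4-(benzyloxy)-3,5-dimethoxyphenyl]-1-oxopropan-2-yl]oxy}-3,5-dimethoxybenzoate, via mixed anhydride 13 (not isolated)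
Conditions: 8 (1.1 equiv), 2,6-lutidine (1.1 equiv), 12 (1.0 equiv), toluene, 0 °C to rt, filter off the lutidinium chloride under N2; then Ni(cod)2 (10 mol %), Ph-BOX (12 mol %, in the antipode that leads to the 2S ketone), [Ir(dF(CF3)ppy)2(dtbbpy)]PF6 (1 mol %), toluene–MeCN, blue LEDs (450 nm), 15 °C
Reagents that add atoms: none
Why: Proposed new method: acid 8 and chloride 12 give the mixed anhydride 13, zerovalent nickel carrying the bis(oxazoline) inserts into an acyl–oxygen bond to give a divalent aroylnickel carboxylate, the excited trivalent iridium photocatalyst takes one electron from the alpha-aryloxy carboxylate, CO2 is lost, the planar C2 radical is captured at nickel, the trivalent acyl(alkyl)nickel reductively eliminates the C1–C2 bond, and divalent iridium returns monovalent nickel to the zerovalent state. The closest known reaction types are the racemic nickel/photoredox CO2 extrusion–recombination of mixed anhydrides of alpha-oxy and alpha-amino acids to ketones, the bis(oxazoline)nickel/photoredox enantioselective acylation of alpha-amino and benzylic radicals, and the nickel-catalysed enantioconvergent reductive coupling of acid chlorides with secondary benzyl chlorides; an enantioconvergent version on an alpha-aryloxy radical has not been shown. No ring is closed. The C2 stereocenter is controlled by the chiral ligand on nickel, which should differentiate the two faces of the prochiral radical in reversible capture followed by irreversible reductive elimination, so both enantiomers of 8 should converge on (S)-14. The step needs site selectivity and freedom from epimerisation: only the alpha-aryloxy carboxylate, not the ring A aroate, is oxidised at this potential and gives a stabilised radical, so insertion on the wrong side of the anhydride is unproductive; the beta-benzyloxy group is no radical leaving group; chloride is filtered off to avoid chlorine-radical hydrogen abstraction at the benzylic ether positions; and the medium holds no base strong enough to enolise the alpha-aryloxy ketone or eliminate benzyl alcohol from it.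

Step 8
Reactants: 14 benzyl 4-{[(2S)-3-(benzyloxy)-1-[4-(benzyloxy)-3,5-dimethoxyphenyl]-1-oxopropan-2-yl]oxy}-3,5-dimethoxybenzoate
Product: 15 4-{[(2S)-3-hydroxy-1-(4-hydroxy-3,5-dimethoxyphenyl)-1-oxopropan-2-yl]oxy}-3,5-dimethoxybenzoic acid (the target)
Conditions: H2 (1 atm), 10% Pd/C, THF–EtOAc, rt; filter, evaporate below 30 °C
Reagents that add atoms: none
Why: Catalytic hydrogenolysis of the three benzylic C–O bonds (aryl benzyl ether, benzyl ester, primary benzyl ether) in a neutral aprotic medium should leave the enolisable C2–H and the beta-hydroxy ketone untouched, while the aryl ketone, conjugated to the 4-oxygen of ring A, should be reduced more slowly, the reaction being stopped after uptake of three equivalents of H2.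

**Compound list**

1 | syringic acid (4-hydroxy-3,5-dimethoxybenzoic acid) | COc1cc(C(=O)O)cc(OC)c1O | starting material
2 | benzyl bromide | BrCc1ccccc1 | starting material
3 | benzyl 4-hydroxy-3,5-dimethoxybenzoate | COc1cc(C(=O)OCc2ccccc2)cc(OC)c1O | intermediate
4 | tert-butyl bromoacetate | CC(C)(C)OC(=O)CBr | starting material
5 | benzyl 4-[2-(tert-butoxy)-2-oxoethoxy]-3,5-dimethoxybenzoate | COc1cc(C(=O)OCc2ccccc2)cc(OC)c1OCC(=O)OC(C)(C)C | intermediate
6 | benzyl chloromethyl ether | ClCOCc1ccccc1 | starting material
7 | benzyl 4-{[3-(benzyloxy)-1-(tert-butoxy)-1-oxopropan-2-yl]oxy}-3,5-dimethoxybenzoate (racemic) | COc1cc(C(=O)OCc2ccccc2)cc(OC)c1OC(COCc3ccccc3)C(=O)OC(C)(C)C | intermediate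
8 | 3-(benzyloxy)-2-{4-[(benzyloxy)carbonyl]-2,6-dimethoxyphenoxy}propanoic acid (racemic) | COc1cc(C(=O)OCc2ccccc2)cc(OC)c1OC(COCc3ccccc3)C(=O)O | intermediate
9 | benzyl 4-(benzyloxy)-3,5-dimethoxybenzoate (formed in the flask in step 5) | COc1cc(C(=O)OCc2ccccc2)cc(OC)c1OCc3ccccc3 | intermediate
10 | 4-(benzyloxy)-3,5-dimethoxybenzoic acid | COc1cc(C(=O)O)cc(OC)c1OCc2ccccc2 | intermediate
11 | oxalyl chloride | ClC(=O)C(=O)Cl | starting material
12 | 4-(benzyloxy)-3,5-dimethoxybenzoyl chloride | COc1cc(C(=O)Cl)cc(OC)c1OCc2ccccc2 | intermediate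
13 | 4-(benzyloxy)-3,5-dimethoxybenzoic 3-(benzyloxy)-2-{4-[(benzyloxy)carbonyl]-2,6-dimethoxyphenoxy}propanoic anhydride (racemic, formed in the flask in step 7) | COc1cc(C(=O)OC(=O)C(COCc2ccccc2)Oc3c(OC)cc(C(=O)OCc4ccccc4)cc3OC)cc(OC)c1OCc5ccccc5 | intermediate
14 | benzyl 4-{[(2S)-3-(benzyloxy)-1-[4-(benzyloxy)-3,5-dimethoxyphenyl]-1-oxopropan-2-yl]oxy}-3,5-dimethoxybenzoate | COc1cc(C(=O)[C@H](COCc2ccccc2)Oc3c(OC)cc(C(=O)OCc4ccccc4)cc3OC)cc(OC)c1OCc5ccccc5 | intermediate
15 | 4-{[(2S)-3-hydroxy-1-(4-hydroxy-3,5-dimethoxyphenyl)-1-oxopropan-2-yl]oxy}-3,5-dimethoxybenzoic acid | COc1cc(C(=O)[C@H](CO)Oc2c(OC)cc(C(=O)O)cc2OC)cc(OC)c1O | target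

Total step count: 8. Longest linear sequence: 6 steps (steps 1, 2, 3, 4, 7, 8); the ring A branch (steps 5, 6) joins at step 7.

**Steps most likely to fail**

1. Step 7 (Proposed new method). What may go wrong: weak facial discrimination when the C2 radical is captured at nickel; epimerisation of the enolisable product in the flask; photoreductive cleavage of the new C2–O bond to ring B by the reduced photocatalyst; unproductive insertion of nickel on the wrong side of the anhydride. The enantiomeric purity of 14 should be checked by chiral HPLC before step 8.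
Fallback (known chemistry; sets out from 5, comes back at 15): an Evans syn-aldol forms the same C1–C2 bond at the alcohol oxidation level. From 5, CF3CO2H in CH2Cl2 should free 2-{4-[(benzyloxy)carbonyl]-2,6-dimethoxyphenoxy}acetic acid F1. Coupling with (R)-4-benzyl-1,3-oxazolidin-2-one (DCC, DMAP cat., CH2Cl2) should give benzyl 4-{2-[(4R)-4-benzyl-2-oxo-1,3-oxazolidin-3-yl]-2-oxoethoxy}-3,5-dimethoxybenzoate F2. Its dibutylboron Z-enolate (Bu2BOTf, iPr2NEt, CH2Cl2, −78 to 0 °C) should add to commercial 4-(benzyloxy)-3,5-dimethoxybenzaldehyde (COc1cc(C=O)cc(OC)c1OCc1ccccc1) through a Zimmerman–Traxler chair to give the syn-aldol benzyl 4-{[(2R,3S)-1-[(4R)-4-benzyl-2-oxo-1,3-oxazolidin-3-yl]-3-[4-(benzyloxy)-3,5-dimethoxyphenyl]-3-hydroxy-1-oxopropan-2-yl]oxy}-3,5-dimethoxybenzoate F3. NaBH4 in THF–H2O should remove the auxiliary reductively without touching the benzoate, giving benzyl 4-{[(1S,2S)-1-[4-(benzyloxy)-3,5-dimethoxyphenyl]-1,3-dihydroxypropan-2-yl]oxy}-3,5-dimethoxybenzoate F4, whose C2 can no longer enolise. DDQ in 1,4-dioxane should oxidise only the electron-rich benzylic C1 carbinol and leave the primary C3 alcohol, giving benzyl 4-{[(2S)-1-[4-(benzyloxy)-3,5-dimethoxyphenyl]-3-hydroxy-1-oxopropan-2-yl]oxy}-3,5-dimethoxybenzoate F5. Hydrogenolysis of its two benzyl groups under the conditions of step 8 should then give 15. The C2 descriptor changes from (2R) in F3 to (S) in F4, F5 and 15 only because the CIP ranks of its two carbon neighbours swap.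

2. Step 8. What may go wrong: over-reduction of the ring A ketone, hydrogenolytic loss of the ring B aryloxy group from C2, or incomplete cleavage of the primary benzyl ether at C3.
Fallback (sets out from 14, comes back at 15): non-reductive Lewis-acid debenzylation with BCl3 and pentamethylbenzene as cation scavenger in CH2Cl2 at −78 °C, quenched cold with MeOH. This should cleave all three benzyl–oxygen bonds without hydrogen and without base, and at this temperature should leave the four methyl ethers. It makes no new compound (F0).

3. Step 3. What may go wrong: Claisen-type attack of the enolate on an ester group, double alkylation, or decomposition of the enolate before it meets the electrophile.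
Fallback (sets out from 3, comes back at 8): commercial O-benzyl-DL-serine is diazotised in the presence of bromide (NaNO2, KBr, aqueous H2SO4, 0 °C) to give 3-(benzyloxy)-2-bromopropanoic acid F6. The sodium phenoxide of 3 then displaces bromide from the sodium carboxylate of F6 (NaH 2.2 equiv, DMF, 0 to 50 °C; Williamson ether synthesis on the alpha-halo carboxylate, which resists elimination better than its ester). Acidification should give 8 directly, with no ester to cleave.

Further compounds
F1 | step 7 | 2-{4-[(benzyloxy)carbonyl]-2,6-dimethoxyphenoxy}acetic acid | COc1cc(C(=O)OCc2ccccc2)cc(OC)c1OCC(=O)O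
F2 | step 7 | benzyl 4-{2-[(4R)-4-benzyl-2-oxo-1,3-oxazolidin-3-yl]-2-oxoethoxy}-3,5-dimethoxybenzoate | COc1cc(C(=O)OCc2ccccc2)cc(OC)c1OCC(=O)N3[C@H](Cc4ccccc4)COC3=O
F3 | step 7 | benzyl 4-{[(2R,3S)-1-[(4R)-4-benzyl-2-oxo-1,3-oxazolidin-3-yl]-3-[4-(benzyloxy)-3,5-dimethoxyphenyl]-3-hydroxy-1-oxopropan-2-yl]oxy}-3,5-dimethoxybenzoate | COc1cc([C@H](O)[C@@H](Oc2c(OC)cc(C(=O)OCc3ccccc3)cc2OC)C(=O)N4[C@H](Cc5ccccc5)COC4=O)cc(OC)c1OCc6ccccc6
F4 | step 7 | benzyl 4-{[(1S,2S)-1-[4-(benzyloxy)-3,5-dimethoxyphenyl]-1,3-dihydroxypropan-2-yl]oxy}-3,5-dimethoxybenzoate | COc1cc([C@H](O)[C@@H](Oc2c(OC)cc(C(=O)OCc3ccccc3)cc2OC)CO)cc(OC)c1OCc4ccccc4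
F5 | step 7 | benzyl 4-{[(2S)-1-[4-(benzyloxy)-3,5-dimethoxyphenyl]-3-hydroxy-1-oxopropan-2-yl]oxy}-3,5-dimethoxybenzoate | COc1cc(C(=O)[C@@H](Oc2c(OC)cc(C(=O)OCc3ccccc3)cc2OC)CO)cc(OC)c1OCc4ccccc4
F0 | step 8 | none | none
F6 | step 3 | 3-(benzyloxy)-2-bromopropanoic acid (racemic) | OC(=O)C(Br)COCc1ccccc1
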